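The numbers of this flask come from no measurement; the result is computed.

Substrate is slow to leave at 40 °C: the making of target by itself has a half-life of 2.29 h. With the leak to other conformer added, the half-life falls to 1.19 h, short against the 8.0 h allowed, so the branching of substrate is the thing to reckon.

in all of them: substrate 1.5 M; other conformer 0.150 M; time 8.0 h

| charge | temperature |
|---|---|
| south-east | 40 °C |
| north | 70 °C |
| north-west | 55 °C |
| east | 85 °C |

    substrate + target → side product (k1 = 0.00161 M⁻¹ min⁻¹, Ea1 = 83.0 kJ mol⁻¹)
    third conformer → third product (k2 = 0.0462 min⁻¹, Ea2 = 92.0 kJ mol⁻¹)
    substrate → target (k3 = 0.00504 min⁻¹, Ea3 = 111 kJ mol⁻¹)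
    other conformer → isomer of the product (k4 = 2.40 min⁻¹, Ea4 = 88.0 kJ mol⁻¹)
    substrate ⇌ other conformer (K5 = 0.104, k5 = 0.00464 min⁻¹, Ea5 = 99.0 kJ mol⁻¹, ΔH5 = −79.0 kJ mol⁻¹)
    other conformer ⇌ third conformer (K6 = 0.355, k6 = 0.183 min⁻¹, Ea6 = 100 kJ mol⁻¹, ΔH6 = 58.0 kJ mol⁻¹)
    (constants at 40 °C)

- percent here means substrate units held: one side product counts as two
- the constants hold at 40 °C; other temperatures follow from the activation energies and enthalpies
- in a conversion other conformer counts as not yet reacted; third conformer counts as reacted

- the flask that comes out highest in amount of target, in percent of the substrate and other conformer together charged, or "all alike" when all lie within 1.5 percentage points (south-east / north / north-west / east / all alike)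
- target at the end, in percent of the substrate and other conformer together charged, south-east
- target at the end, in percent of the substrate and other conformer together charged, north
- target at the end, in percent of the substrate and other conformer together charged, north-west
- target at the end, in percent of the substrate and other conformer together charged, east

Other conformer drains to isomer of the product far faster than substrate leaks into it, 2.40 min⁻¹ against 0.00464 min⁻¹ at 40 °C and 168 min⁻¹ against 0.551 min⁻¹ in east, so it stays at a low steady level, and one selectivity factor B describes the branching. Let kT be the constant for making target, kL the forward leak, K the leak's equilibrium constant and kI the drain to isomer; then B = kT/kL + kT/(K·kI), a direct term plus a return term.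

Logarithms show which numbers must be good. From the coldest flask to the hottest, the direct term climbs 0.252 powers of ten, on an energy difference of 12.0 kJ mol⁻¹. The return term climbs 2.14 powers on 102 kJ mol⁻¹, so the enthalpy of the leak must be known well. In south-east the route through third conformer, which B leaves out, takes 0.627 % of the other conformer. A factor of 2 in kL moves the south-east substrate share B/(1+B) from 52.5 % to 36.0 %, so kL matters.

Now the numbers. At 40 °C the terms are 1.09 and 0.0202, giving B, the substrate ending in target per substrate lost for good to isomer, of 1.11. In east they are 1.94 and 2.77, so B is 4.71.

Multiplying the share by the substrate charged, and adding the returning part of the charged other conformer, gives an estimate of target with side product and third conformer left out: 47.8 % in south-east, 54.4 % in north-west, 64.6 % in north and 79.4 % in east. East stands highest. The reckoning stops at these estimates.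

The forecast names east, with 40 % in south-east, 47.8 % in north-west, 58.1 % in north and 71.9 % in east, each below the estimate above for its flask. Its ground: “The other conformer is therefore kept at steady state.”

The flasks give 40.0 % in south-east, 47.8 % in north-west, 58.0 % in north and 71.9 % in east, so east comes out highest, as forecast. In east the forward making of target runs at 1.9 times the forward leak at 0.00845 h, while B stands above that at 4.71, and target ends 7.5 percentage points under the estimate. The repeat of east at 100 °C has a B of 13.3 and an estimate of 91.5 %, and it gives 84.1 % of target, 7.4 points under it.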